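**Analysis of the target**

The target 17, 2,3,5-tribromo-6-(2,4-dibromophenoxy)phenol, is a pentabrominated diaryl ether: two benzene rings joined through one oxygen, with no further ring and no chain. It has no stereocentre, so nothing configurational has to be set and its SMILES carries no descriptors. Ring A, the phenol ring, is numbered here C1 (OH), C2 (O-aryl), C3 (Br), C4 (H), C5 (Br), C6 (Br); ring B is the 2,4-dibromophenoxy ring, with C1' on oxygen and bromine at C2' and C4'. The sensitive groups are the five aryl C–Br bonds, which exclude zerovalent palladium or nickel, alkyllithium reagents, dissolving metals and hydrogenolysis, and the free, electron-poor phenol. The difficulty is the pattern of ring A: the hydroxyl group, the strongest director, points to C4 and C6, yet C4 must stay hydrogen while C3 and C5, both meta to the hydroxyl, must carry bromine, so bromination of a preformed 2-aryloxyphenol cannot give the pattern. The ether oxygen also sits between two ortho-substituted carbons (C2 between C1–OH and C3–Br, C1' beside C2'–Br), so a late C–O coupling would be hindered as well as incompatible with the bromides. The strategy rests on one observation: the run C3(Br)–C4(H)–C5(Br)–C6 of ring A is, atom for atom, the C3–C6 diene portion of 3,5-dibromo-2-pyrone 2, and the adjacent heteroatom-bearing carbons C1 and C2 can be the two carbons of an alkyne that already carries ring B through the ether oxygen.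

**Retrosynthetic reasoning**

C6–Br. The last bond made is C6–Br, so it is the first one cut. The pyrone carbon that becomes C6 necessarily carries hydrogen, and in phenol 16 the C1 hydroxyl can deliver an electrophilic bromine to its single free ortho position. The only other free position, C4, is para to the hydroxyl but lies between the C3 and C5 bromines. The forward reaction has to achieve ortho over para selectivity on a ring with exactly two free positions.

C1–O. Phenol 16 is traced back to arylboronate 15 by exchanging the C1–O bond for a C1–B bond. An alkyne cannot carry a free hydroxyl group, and a second ether oxygen on the alkyne would have to be told apart from the diaryl ether oxygen at the end. Boron is a robust oxygen surrogate that survives heating, and its ipso oxidation is regiospecific and mild enough for the five bromides.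

C2–C3 and C1–C6 (the key disconnection). Ring A of 15 is opened into pyrone 2 and alkynylboronate 13. These two bonds divide the ring into a four-carbon piece that carries exactly the Br/H/Br pattern and a two-carbon piece that carries both heteroatoms. Any other pair of bonds would split the bromines from their ready-made carrier or break the C2–O bond. The gain is twofold: C3–Br, C4–H and C5–Br are fixed by connectivity and not by directing effects, and the hindered O–C2 bond is never made by coupling, because the oxygen arrives already bonded to ring B and to the alkyne carbon. The forward reaction must be a regioselective [4+2] cycloaddition followed by decarboxylative cycloreversion of the bridged lactone 14.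

C(sp)–B. Boronate 13 is cut at its C–B bond to the terminal aryloxyacetylene 9 and the alkoxyboronate 10, through acetylide 11 and ate complex 12. The metalation has to use an amide base, because an alkyllithium would exchange with the ring B bromines.

The alkyne on oxygen. Alkyne 9 is traced through the bromovinyl ether 8, the vicinal dibromide 7 and the vinyl ether 6 to the bromoethyl ether 5, and from there to phenol 3 and the two-carbon electrophile 4. The triple bond is thus built on the phenol oxygen by one alkylation and three eliminations. Ring B is bought complete with both bromines as 3, and every step uses bases that neither exchange with nor metalate an aryl bromide.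

The pyrone. Pyrone 2 is traced to coumalic acid 1: the C5 bromine replaces the carboxyl group by ipso bromination with decarboxylation, and the C3 bromine enters by ordinary electrophilic substitution at the α-carbon of the pyrone.

**Alternatives that were turned down**

Alternative 1: Ring A is cut at C2–C3 and C5–C6 into a ketone piece, 1-(2,4-dibromophenoxy)propan-2-one A1, and a nitro-dialdehyde piece, sodium nitromalonaldehyde A2. In the forward direction both α-carbons of A1 condense with the two formyl carbons of A2 in aqueous base, closing ring A as 2-(2,4-dibromophenoxy)-4-nitrophenol A3.
- For it: A1 comes in one alkylation from 3, the ether and the hydroxyl group are in place, and the three remaining ring A hydrogens of A3 (C3, C5, C6) are exactly the three positions that need bromine. Ring A could therefore be brominated exhaustively with no regiochemical question. On this point the alternative is stronger than the chosen route, and on paper it is no longer.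
- Against it: in A3 the carbon C4 carries a nitro group that must end as hydrogen. That needs a nitro reduction in the presence of C–Br bonds, then diazotisation of an amine para to a free hydroxyl group, where loss of the phenolic proton from the diazonium ion competes, and a reductive dediazoniation. Bromination at C3 and C5, both ortho to the nitro group and one wedged between nitro and aryloxy, would need forcing conditions that put the free C6' position of ring B at risk, or else prior reduction to an oxidation-prone amine. A2 is a shock-sensitive salt.
- Comparison: the chosen strategy gives up the perfectly determined bromination of this alternative. In return C4–H is built in, there is no nitrogen to remove, no energetic reagent is used, and the single electrophilic bromination is directed to the one free ortho position of a phenol.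

Alternative 2: The bonds O–C1' and C2'–Br of ring B are cut, so ring B comes from an aryne. In the forward direction the phenoxide of 3,4,6-tribromo-2-methoxyphenol A4 adds to the aryne released by fluoride from 2-(trimethylsilyl)phenyl trifluoromethanesulfonate A5, and the aryl anion takes bromine from 1,2-dibromo-1,1,2,2-tetrachloroethane A6, giving 1,2,5-tribromo-4-(2-bromophenoxy)-3-methoxybenzene A7.
- For it: the step is convergent and metal-free, A5 is a standard aryne precursor that is unmasked under mild conditions, the hindered ether is formed without a coupling catalyst, and the ortho bromine is set in the same operation. In convergence it is at least as good as the chosen route.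
- Against it: A7 still lacks the C4' bromine, so a para bromination of ring B and a cleavage of the methyl ether follow. The phenoxide of A4 is flanked on both sides and electron-poor, hence a weak nucleophile for the aryne from A5. The aryl anion must be brominated by A6 faster than it is protonated, while A6 can also attack the phenoxide. Above all, A4 contains the whole regiochemical problem of ring A (a bromine ortho to the methoxy group and meta to the hydroxyl, hydrogen para to the methoxy group), which simple bromination of the unbrominated parent of A4 is not sure to deliver and which the key step does nothing to solve.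
- Comparison: the chosen strategy makes the ring A pattern instead of presupposing it.

Alternative 3: Ring B is cut at C1'–C2' and C5'–C6'. In the forward direction the ethynyl ether of ring A, 1,2,5-tribromo-4-(ethynyloxy)-3-methoxybenzene A8, reacts with pyrone 2 by the same thermal [4+2] cycloaddition and decarboxylation to give 1,2,5-tribromo-4-(2,4-dibromophenoxy)-3-methoxybenzene A9, and cleavage of the methyl ether of A9 then gives the target.
- For it: A8 is a simple terminal ynol ether with no boron, a better-precedented partner for 2 than boronate 13. After A9 only one deprotection follows, and there is no late electrophilic bromination. On certainty of the cycloaddition and on the endgame this alternative is stronger.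
- Against it: the cycloaddition is spent on ring B, the ring that is commercially available as 3, while the hard ring must be made beforehand as A4, with the same unsolved pattern as in alternative 2. The ethynyl ether of A8 then has to be assembled on that doubly flanked, acidic phenol in four steps, and its electron-poor, crowded aryloxy group makes A8 a weaker donor dienophile.
- Comparison: the chosen strategy uses the Br–H–Br imprint of the pyrone where it is needed, on ring A, and starts both halves from commercial materials.

Key step: step 7

**Route**

Remark on the chemistry: 8 is drawn as the Z isomer expected from anti elimination; any E isomer should converge on the same alkyne 9 in step 5, if more slowly. Compounds 7 and 14 are racemic and their stereocentres do not survive into later compounds.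

Step 1
Reactants: 1 coumalic acid (2-oxo-2H-pyran-5-carboxylic acid)
Product: 2 3,5-dibromo-2H-pyran-2-one
Conditions: NBS (2.2 equiv), LiOAc (cat.), MeCN/H2O, rt
Reagents that add atoms: N-bromosuccinimide, O=C1CCC(=O)N1Br
Why: Ipso bromination with decarboxylation of the coumalate at C5 (a Hunsdiecker-type bromodecarboxylation), followed by electrophilic bromination at the nucleophilic α-carbon C3 of the pyrone; both are the enol-type positions of the ring, so two equivalents of NBS should give 2 directly.

Step 2
Reactants: 3 2,4-dibromophenol; 4 1,2-dibromoethane (large excess)
Product: 5 2,4-dibromo-1-(2-bromoethoxy)benzene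
Conditions: K2CO3, MeCN, reflux
Reagents that add atoms: none
Why: Williamson ether synthesis; the acidic phenol is fully ionised by K2CO3, and the excess of 4 suppresses a second alkylation to the bis(aryloxy)ethane.

Step 3
Reactants: 5 2,4-dibromo-1-(2-bromoethoxy)benzene
Product: 6 2,4-dibromo-1-(ethenyloxy)benzene
Conditions: KOtBu, THF, 0 °C → rt
Reagents that add atoms: none
Why: E2 dehydrobromination of a primary β-aryloxyethyl bromide by a hindered alkoxide, the standard entry to aryl vinyl ethers; KOtBu at this temperature does not touch aryl C–Br or C–H bonds.

Step 4
Reactants: 6 2,4-dibromo-1-(ethenyloxy)benzene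
Product: 8 2,4-dibromo-1-{[(Z)-2-bromoethenyl]oxy}benzene, via racemic vicinal dibromide 7 (not isolated)
Conditions: Br2 (1.0 equiv), CH2Cl2, −78 °C; then DBU, −78 °C → rt
Reagents that add atoms: bromine, BrBr
Why: Electrophilic addition of Br2 to the electron-rich enol ether double bond is far faster than substitution on the deactivated ring B; the α-bromo ether 7 then loses HBr through its labile α-bromide by base-induced anti elimination, which should give mainly the Z β-bromovinyl ether, as in the classical preparation of such ethers.

Step 5
Reactants: 8 2,4-dibromo-1-{[(Z)-2-bromoethenyl]oxy}benzene
Product: 9 2,4-dibromo-1-(ethynyloxy)benzene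
Conditions: KOtBu, THF, −78 → 0 °C; cold work-up, kept in solution and used at once
Reagents that add atoms: none
Why: Anti-periplanar E2 dehydrobromination of a vinyl bromide (in Z-8 the hydrogen on the oxygen-bearing carbon is trans to bromine), the classical route to aryloxyacetylenes; the base is too weak to metalate ring B.

Step 6
Reactants: 9 2,4-dibromo-1-(ethynyloxy)benzene; 10 2-isopropoxy-4,4,5,5-tetramethyl-1,3,2-dioxaborolane
Product: 13 2-[(2,4-dibromophenoxy)ethynyl]-4,4,5,5-tetramethyl-1,3,2-dioxaborolane, via lithium aryloxyacetylide 11 (not isolated), via lithium alkynyl(isopropoxy)borate 12 (not isolated)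
Conditions: LiN(SiMe3)2, THF, −78 °C; 10, −78 °C; HCl (1.0 equiv) in Et2O, −78 °C → rt
Reagents that add atoms: none
Why: Deprotonation of the terminal alkyne, borylation of the acetylide with an alkoxyboronate and collapse of the ate complex with one equivalent of anhydrous acid is the standard preparation of alkynylboronates; LiN(SiMe3)2 is strong enough for the acidic sp C–H but cannot exchange with the aryl bromides or metalate C3'–H between them, which is why it is preferred to an alkyllithium.

Step 7
Reactants: 2 3,5-dibromo-2H-pyran-2-one; 13 2-[(2,4-dibromophenoxy)ethynyl]-4,4,5,5-tetramethyl-1,3,2-dioxaborolane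
Product: 15 2-[3,5-dibromo-2-(2,4-dibromophenoxy)phenyl]-4,4,5,5-tetramethyl-1,3,2-dioxaborolane, via bridged bicyclic lactone 14 (not isolated)
Conditions: 13 (1.5 equiv), xylenes, 130 °C, sealed tube
Reagents that add atoms: none
Why: This is the thermal Diels–Alder/retro-Diels–Alder benzannulation of a 2-pyrone with an alkyne; the closest known case is the cycloaddition of 2-pyrones with alkynylboronates to give arylboronates, and 13 is a new member of that dienophile class. Pyrone 2 reacts as an electron-poor diene through C3–C6, with C6, the position conjugate to the lactone carbonyl, as its electrophilic terminus and C3 as the α-carbon. In 13 the ether oxygen pushes electron density onto the boron-bearing carbon and the empty boron p orbital stabilises charge there, so that carbon is the nucleophilic terminus and should bond to C6, leaving the oxygen-bearing carbon to bond to the bromine-bearing C3, the sense expected for donor-substituted dienophiles with 2-pyrones. Ring A is closed as a six-membered carbocycle by a concerted, suprafacial [4π+2π] cycloaddition that forms C1–C6 and C2–C3 and gives the 2-oxabicyclo[2.2.2]octadienone 14. Lactone 14 then loses CO2 by a retro-[4+2] reaction driven by aromatisation, so its two bridgehead stereocentres are transient and 15 has none. The step needs regioselectivity (aryloxy carbon next to C3–Br, boron at C1); the matched donor and acceptor polarisation of 13 secures it, and sterics support it because the bulky boronate ends up beside the unsubstituted C6–H. It also needs the C–Br bonds to stay intact, which holds because no metal or nucleophile is present. Unlike alkyl ynol ethers, 13 has no β-hydrogen on its oxygen substituent and cannot fragment to a ketene on heating.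

Step 8
Reactants: 15 2-[3,5-dibromo-2-(2,4-dibromophenoxy)phenyl]-4,4,5,5-tetramethyl-1,3,2-dioxaborolane
Product: 16 3,5-dibromo-2-(2,4-dibromophenoxy)phenol
Conditions: NaBO3·4H2O, THF/H2O, rt
Reagents that add atoms: sodium perborate tetrahydrate (NaBO3·4H2O; dimeric peroxoborate, water of crystallisation omitted), [Na+].[Na+].O[B-]1(O)OO[B-](O)(O)OO1
Why: Oxidation of an arylboronate by peroxoborate, with 1,2-migration of the aryl group from boron to oxygen and hydrolysis, puts the hydroxyl exactly on the carbon that carried boron; the mildly basic conditions leave the aryl bromides and the diaryl ether alone.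

Step 9
Reactants: 16 3,5-dibromo-2-(2,4-dibromophenoxy)phenol
Product: 17 2,3,5-tribromo-6-(2,4-dibromophenoxy)phenol
Conditions: NBS (1.0 equiv), iPr2NH (10 mol %), CH2Cl2, 0 °C → rt
Reagents that add atoms: N-bromosuccinimide, O=C1CCC(=O)N1Br
Why: Amine-catalysed ortho bromination of a phenol: NBS and the secondary amine form an N-bromoamine that hydrogen-bonds to the phenol OH and delivers the bromine to the adjacent carbon C6, while the para position C4 is shielded by the C3 and C5 bromines; one equivalent of NBS limits overbromination.

**Compound list**

1 | coumalic acid (2-oxo-2H-pyran-5-carboxylic acid) | OC(=O)C1=COC(=O)C=C1 | starting material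
2 | 3,5-dibromo-2H-pyran-2-one | O=C1OC=C(Br)C=C1Br | intermediate
3 | 2,4-dibromophenol | Oc1ccc(Br)cc1Br | starting material
4 | 1,2-dibromoethane | BrCCBr | starting material
5 | 2,4-dibromo-1-(2-bromoethoxy)benzene | BrCCOc1ccc(Br)cc1Br | intermediate
6 | 2,4-dibromo-1-(ethenyloxy)benzene | C=COc1ccc(Br)cc1Br | intermediate
7 | 2,4-dibromo-1-(1,2-dibromoethoxy)benzene (racemic, not isolated) | BrCC(Br)Oc1ccc(Br)cc1Br | intermediate
8 | 2,4-dibromo-1-{[(Z)-2-bromoethenyl]oxy}benzene | Br/C=C\Oc1ccc(Br)cc1Br | intermediate
9 | 2,4-dibromo-1-(ethynyloxy)benzene | C#COc1ccc(Br)cc1Br | intermediate
10 | 2-isopropoxy-4,4,5,5-tetramethyl-1,3,2-dioxaborolane | CC(C)OB1OC(C)(C)C(C)(C)O1 | starting material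
11 | lithium (2,4-dibromophenoxy)acetylide (not isolated) | [Li]C#COc1ccc(Br)cc1Br | intermediate
12 | lithium [(2,4-dibromophenoxy)ethynyl](isopropoxy)(pinacolato)borate (not isolated) | [Li+].CC(C)O[B-]1(C#COc2ccc(Br)cc2Br)OC(C)(C)C(C)(C)O1 | intermediate
13 | 2-[(2,4-dibromophenoxy)ethynyl]-4,4,5,5-tetramethyl-1,3,2-dioxaborolane | CC1(C)OB(C#COc2ccc(Br)cc2Br)OC1(C)C | intermediate
14 | 4,7-dibromo-5-(2,4-dibromophenoxy)-6-(4,4,5,5-tetramethyl-1,3,2-dioxaborolan-2-yl)-2-oxabicyclo[2.2.2]octa-5,7-dien-3-one (racemic, not isolated) | O=C1OC2C(Br)=CC1(Br)C(Oc3ccc(Br)cc3Br)=C2B4OC(C)(C)C(C)(C)O4 | intermediate
15 | 2-[3,5-dibromo-2-(2,4-dibromophenoxy)phenyl]-4,4,5,5-tetramethyl-1,3,2-dioxaborolane | CC1(C)OB(c2cc(Br)cc(Br)c2Oc2ccc(Br)cc2Br)OC1(C)C | intermediate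
16 | 3,5-dibromo-2-(2,4-dibromophenoxy)phenol | Oc1cc(Br)cc(Br)c1Oc1ccc(Br)cc1Br | intermediate
17 | 2,3,5-tribromo-6-(2,4-dibromophenoxy)phenol | Oc1c(Br)c(Br)cc(Br)c1Oc1ccc(Br)cc1Br | target

**Step count and risks**

Total: 9 steps. Longest linear sequence: 8 steps, from 3 to 17 (steps 2 to 9); step 1 is a one-step branch that joins at step 7.

Step 7 (key step). The push–pull alkyne 13 may oligomerise or decompose thermally faster than it undergoes the slow bimolecular cycloaddition, and regiocontrol may erode if the bulk of the aryloxy group beside C3–Br outweighs the electronic bias. The fallback abandons the cycloaddition and reaches ring A by substitution on a preformed ring. It sets out from phenol 3: nucleophilic aromatic substitution of fluoride in commercial 3,5-dibromo-2-fluorobenzaldehyde (K2CO3, DMF, heat), activated by the ortho formyl group, should give 3,5-dibromo-2-(2,4-dibromophenoxy)benzaldehyde F1. Baeyer–Villiger (Dakin-type) oxidation with mCPBA, with migration of the ortho-oxygenated aryl group, should give 3,5-dibromo-2-(2,4-dibromophenoxy)phenyl formate F2, and methanolysis (K2CO3, MeOH) returns to the route at phenol 16.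

Step 6. The acid that collapses ate complex 12 may instead protonate the electron-rich alkyne carbon, leading to addition across the ynol ether or loss of boron; the product may also hydrolyse during isolation. The fallback replaces boron by silicon as the placeholder at C1 and introduces boron only after the ring exists. It sets out from alkyne 9: acetylide 11, made as before with LiN(SiMe3)2, is silylated with Me3SiCl, with no acid needed, to give [(2,4-dibromophenoxy)ethynyl]trimethylsilane F3. Heating F3 with pyrone 2 should give, by the same cycloaddition and decarboxylation with the silicon-bearing carbon bonding to C6, [3,5-dibromo-2-(2,4-dibromophenoxy)phenyl]trimethylsilane F4. Ipso borodesilylation with BBr3 in CH2Cl2 gives dibromo[3,5-dibromo-2-(2,4-dibromophenoxy)phenyl]borane F5, and pinacol with Et3N converts it into arylboronate 15, where the route is rejoined.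

Step 9. Bromination may occur in part at C4, para to the hydroxyl, or twice, because both free positions are activated by the same hydroxyl group and the steric shielding of C4 is the only intrinsic bias. The fallback turns the hydroxyl into a directing group for C–H activation. It sets out from phenol 16: carbamoylation (Me2NCOCl, K2CO3) gives 3,5-dibromo-2-(2,4-dibromophenoxy)phenyl dimethylcarbamate F6, whose only ortho C–H is C6. Carbamate-directed ortho C–H bromination catalysed by Pd(OAc)2 with NBS and p-TsOH runs between divalent and tetravalent palladium and so should not insert into C–Br bonds; it should give 2,3,5-tribromo-6-(2,4-dibromophenoxy)phenyl dimethylcarbamate F7. Hydrolysis (KOH, EtOH/H2O, reflux) then arrives at the target 17.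

Step 5. The terminal aryloxyacetylene 9 may oligomerise on concentration, or tert-butoxide may add across the ynol ether, so that little 9 reaches the next step. The fallback gives up isolating the free alkyne. It sets out from bromovinyl ether 8: slow addition of LiN(iPr)2 (2 equiv) to 8 in THF at −78 °C should effect elimination and metalation in one flask and give acetylide 11 directly, the amide never being in excess over the far more acidic alkyne C–H; the route is rejoined at 11, which is borylated with 10 as in step 6. No new compound is made.

**Further compounds**

F1 | step 7 | 3,5-dibromo-2-(2,4-dibromophenoxy)benzaldehyde | O=Cc1cc(Br)cc(Br)c1Oc1ccc(Br)cc1Br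
F2 | step 7 | 3,5-dibromo-2-(2,4-dibromophenoxy)phenyl formate | O=COc1cc(Br)cc(Br)c1Oc1ccc(Br)cc1Br
F3 | step 6 | [(2,4-dibromophenoxy)ethynyl]trimethylsilane | C[Si](C)(C)C#COc1ccc(Br)cc1Br
F4 | step 6 | [3,5-dibromo-2-(2,4-dibromophenoxy)phenyl]trimethylsilane | C[Si](C)(C)c1cc(Br)cc(Br)c1Oc1ccc(Br)cc1Br
F5 | step 6 | dibromo[3,5-dibromo-2-(2,4-dibromophenoxy)phenyl]borane | BrB(Br)c1cc(Br)cc(Br)c1Oc1ccc(Br)cc1Br
F6 | step 9 | 3,5-dibromo-2-(2,4-dibromophenoxy)phenyl dimethylcarbamate | CN(C)C(=O)Oc1cc(Br)cc(Br)c1Oc1ccc(Br)cc1Br
F7 | step 9 | 2,3,5-tribromo-6-(2,4-dibromophenoxy)phenyl dimethylcarbamate | CN(C)C(=O)Oc1c(Br)c(Br)cc(Br)c1Oc1ccc(Br)cc1Br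
F0 | step 5 | none | none
A1 | alternative 1 | 1-(2,4-dibromophenoxy)propan-2-one | CC(=O)COc1ccc(Br)cc1Br
A2 | alternative 1 | sodium nitromalonaldehyde | [Na+].[O-]C=C(C=O)[N+](=O)[O-]
A3 | alternative 1 | 2-(2,4-dibromophenoxy)-4-nitrophenol | Oc1ccc(cc1Oc1ccc(Br)cc1Br)[N+](=O)[O-]
A4 | alternative 2 | 3,4,6-tribromo-2-methoxyphenol | COc1c(O)c(Br)cc(Br)c1Br
A5 | alternative 2 | 2-(trimethylsilyl)phenyl trifluoromethanesulfonate | C[Si](C)(C)c1ccccc1OS(=O)(=O)C(F)(F)F
A6 | alternative 2 | 1,2-dibromo-1,1,2,2-tetrachloroethane | ClC(Cl)(Br)C(Cl)(Cl)Br
A7 | alternative 2 | 1,2,5-tribromo-4-(2-bromophenoxy)-3-methoxybenzene | COc1c(Br)c(Br)cc(Br)c1Oc1ccccc1Br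
A8 | alternative 3 | 1,2,5-tribromo-4-(ethynyloxy)-3-methoxybenzene | COc1c(Br)c(Br)cc(Br)c1OC#C
A9 | alternative 3 | 1,2,5-tribromo-4-(2,4-dibromophenoxy)-3-methoxybenzene | COc1c(Br)c(Br)cc(Br)c1Oc1ccc(Br)cc1Br
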